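**Plan**

1. Ring numbering used throughout: O1, C2 (CH3), C3 (CH2OH), C4 (CH2CO2R, R = 2-(3,4-dihydroxyphenyl)ethyl), C5 (CO2Me), C6.
2. Retrosynthetic cuts, in order: the three O–benzyl bonds; the ring bond C3–C4 (6-exo radical closure, with the C3 radical coming from a C3 carboxyl as its N-acyloxyphthalimide); C4–C5 (Heck); C5–I; O1–C6 (oxa-Michael); C3–CH2O (enolate alkylation).
3. Enabling feature: O1 and C4 are cis on the C5=C6 enol ether double bond. In the open form a C3 radical tethered through C2–O1 therefore sits six atoms from C4, the β-carbon of a C4H=CH–CO2R enoate. Closing C3–C4 makes the dihydropyran and turns the enoate into the C4 acetate arm.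
4. Forward: the chain grows linearly (C2–C3 unit, then O1–C6=C5, then C4 with the hydroxytyrosol ester); the single ring closes in step 9 and hydrogenolysis finishes the route.
5. Stereochemistry: C2 is taken from an (R)-3-hydroxybutanoate; C3 and C4 are set in step 9 under control of C2 (all-equatorial half-chair); the C3 centre made in step 1 is erased at the radical stage.
6. Remark: benzyl ethers protect all three hydroxyl groups; they are inert to every step before the last, and the ester-conjugated C5=C6 bond is assumed to survive mild hydrogenolysis.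

Key step: step 9

**Route**

Step 1
Reactants: 1 tert-butyl (R)-3-hydroxybutanoate; 2 benzyl chloromethyl ether
Product: 4 tert-butyl (2R,3R)-2-[(benzyloxy)methyl]-3-hydroxybutanoate, via dilithium alkoxide enolate 3 (not isolated)
Conditions: LiN(i-Pr)2 (2.2 equiv), THF, −78 to −20 °C; then 2 (1.1 equiv), DMPU, −78 to −20 °C; aq NH4Cl
Reagents that add atoms: lithium diisopropylamide, [Li+].CC(C)[N-]C(C)C (its lithium stays only in 3)
Why: Fráter–Seebach alkylation, in which the lithium-chelated alkoxide enolate is attacked by the chloromethyl ether on the face opposite the carbinol methyl group and should give the anti (2R,3R) product; this new centre (later C3 of the ring) becomes planar in step 9, so its purity is not critical.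

Step 2
Reactants: 4 tert-butyl (2R,3R)-2-[(benzyloxy)methyl]-3-hydroxybutanoate; 5 methyl propiolate
Product: 6 tert-butyl (2R,3R)-2-[(benzyloxy)methyl]-3-{[(E)-3-methoxy-3-oxoprop-1-en-1-yl]oxy}butanoate
Conditions: N-methylmorpholine (1.2 equiv), 5 (1.5 equiv), CH2Cl2, rt
Reagents that add atoms: none
Why: The amine-catalysed oxa-Michael addition of an alcohol to a propiolate (through the β-ammonium acrylate) should form the O1–C6 bond as the E β-alkoxyacrylate, and the base is too weak to cause retro-aldol cleavage or β-elimination of the hydroxy ester.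

Step 3
Reactants: 6 tert-butyl (2R,3R)-2-[(benzyloxy)methyl]-3-{[(E)-3-methoxy-3-oxoprop-1-en-1-yl]oxy}butanoate
Product: 8 tert-butyl (2R,3R)-2-[(benzyloxy)methyl]-3-{[(Z)-2-iodo-3-methoxy-3-oxoprop-1-en-1-yl]oxy}butanoate, via iodo acetate adduct 7 (not isolated)
Conditions: NIS (1.3 equiv), AcOH (3 equiv), CH2Cl2, rt, dark; then Et3N (4 equiv), rt
Reagents that add atoms: N-iodosuccinimide, O=C1CCC(=O)N1I; acetic acid, CC(=O)O (its acetate stays only in 7)
Why: Iodoacetoxylation of the push–pull enol ether at its nucleophilic α-carbon (the future C5) followed by base-induced loss of acetic acid is the standard addition–elimination route from β-alkoxyacrylates to (Z)-α-iodo-β-alkoxyacrylates, acetate being expelled in preference to the alkoxide and iodine ending cis to the ether oxygen.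

Step 4
Reactants: 9 hydroxytyrosol
Product: 10 2-[3,4-bis(benzyloxy)phenyl]ethanol
Conditions: BnBr (2.2 equiv), K2CO3 (3 equiv), acetone, reflux, N2
Reagents that add atoms: benzyl bromide, BrCc1ccccc1
Why: Williamson etherification in which carbonate deprotonates only the two phenols, so the primary alcohol should remain free.

Step 5
Reactants: 10 2-[3,4-bis(benzyloxy)phenyl]ethanol; 11 acryloyl chloride
Product: 12 2-[3,4-bis(benzyloxy)phenyl]ethyl acrylate
Conditions: Et3N (1.5 equiv), CH2Cl2, 0 °C
Reagents that add atoms: none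
Why: Nucleophilic acyl substitution of the acid chloride by the primary alcohol, with Et3N as the HCl acceptor, should give the acrylate cleanly at 0 °C.

Step 6
Reactants: 8 tert-butyl (Z)-α-iodo-β-alkoxyacrylate ester; 12 2-[3,4-bis(benzyloxy)phenyl]ethyl acrylate
Product: 13 1-{2-[3,4-bis(benzyloxy)phenyl]ethyl} 5-methyl (2E,4E)-4-[({(2R,3R)-3-[(benzyloxy)methyl]-4-(tert-butoxy)-4-oxobutan-2-yl}oxy)methylidene]pent-2-enedioate
Conditions: Pd(OAc)2 (10 mol %), n-Bu4NCl (1 equiv), NaHCO3 (2.5 equiv), DMF, 50 °C
Reagents that add atoms: none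
Why: Mizoroki–Heck reaction under ligand-free phase-transfer conditions, in which oxidative addition of the alkenyl iodide to zerovalent palladium, syn insertion of the acrylate at its unsubstituted terminus and syn β-hydride elimination should form the C4–C5 bond as the E enoate with retention of the enol ether geometry (O1 and C4 cis).

Step 7
Reactants: 13 tert-butyl ester dienoate
Product: 14 (2R,3R)-2-[(benzyloxy)methyl]-3-{[(1E,3E)-5-{2-[3,4-bis(benzyloxy)phenyl]ethoxy}-2-(methoxycarbonyl)-5-oxopenta-1,3-dien-1-yl]oxy}butanoic acid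
Conditions: CF3CO2H/CH2Cl2 (1:4), 0 °C to rt
Reagents that add atoms: none
Why: Acidolysis of the tert-butyl ester through the tert-butyl cation, lost as 2-methylpropene, should leave the methyl and phenethyl esters, the benzyl ethers and the acceptor-substituted enol ether (not hydrolysed without water) untouched.

Step 8
Reactants: 14 dienoate acid; 15 N-hydroxyphthalimide
Product: 16 1,3-dioxoisoindolin-2-yl (2R,3R)-2-[(benzyloxy)methyl]-3-{[(1E,3E)-5-{2-[3,4-bis(benzyloxy)phenyl]ethoxy}-2-(methoxycarbonyl)-5-oxopenta-1,3-dien-1-yl]oxy}butanoate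
Conditions: DIC (1.2 equiv), DMAP (5 mol %), CH2Cl2, 0 °C to rt
Reagents that add atoms: none
Why: Carbodiimide (Steglich-type) esterification with the acidic N-hydroxyphthalimide should give the redox-active ester, the low temperature and merely catalytic DMAP limiting β-elimination of the O1 leaving group from the activated acid.

Step 9
Reactants: 16 N-acyloxyphthalimide of the dienoate ether
Product: 17 methyl (2R,3R,4S)-3-[(benzyloxy)methyl]-4-(2-{2-[3,4-bis(benzyloxy)phenyl]ethoxy}-2-oxoethyl)-2-methyl-3,4-dihydro-2H-pyran-5-carboxylate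
Conditions: [Ru(bpy)3](PF6)2 (1 mol %), Hantzsch ester (1.5 equiv), i-Pr2NEt·HBF4 (1 equiv), CH2Cl2 (0.02 M), blue LEDs, rt
Reagents that add atoms: none
Why: The photoexcited tris(2,2'-bipyridine)ruthenium salt is quenched by the Hantzsch ester and the reduced complex passes one electron to the phthalimide ester, which fragments to phthalimide anion, CO2 and the secondary C3 radical; this nucleophilic radical adds to C4, the β-carbon of the E enoate, and the resulting α-ester radical is capped by hydrogen from the Hantzsch ester. The closest known reaction type is the reductive decarboxylative Giese addition of N-acyloxyphthalimides under visible-light photoredox conditions, used here intramolecularly in the manner of 6-exo closures of alkyl radicals onto enoates held by an arene or cis-alkene ether tether. The dihydropyran ring (O1, C2, C3, C4, C5, C6) closes 6-exo-trig, whereas 4-exo attack at C6, 5-endo attack at C5 and 7-endo attack at the enoate α-carbon are disfavoured by geometry or polarity. C4 is set by C2: the diene must be s-trans because an inward acceptor chain would collide with O1, so the chain becomes pseudo-equatorial and the face of C4 that is attacked should be the one that keeps the C2 methyl equatorial in the half-chair transition state, while C3 is set by the benzyloxymethyl group taking the outward, equatorial position on the planar radical, which leads to the 2,3-trans-3,4-trans (2R,3R,4S) ring. The step needs ring closure to outrun hydrogen transfer to the C3 radical, which the low concentration and the cis placement of O1 and C4 on the C5=C6 double bond should secure, and the configuration at C3 of 16 is irrelevant because that centre becomes planar.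

Step 10
Reactants: 17 tribenzyl ether of the target
Product: 18 methyl (2R,3R,4S)-4-{2-[2-(3,4-dihydroxyphenyl)ethoxy]-2-oxoethyl}-3-(hydroxymethyl)-2-methyl-3,4-dihydro-2H-pyran-5-carboxylate
Conditions: H2 (1 atm), 10% Pd/C, EtOAc/MeOH, rt
Reagents that add atoms: none
Why: Hydrogenolysis over palladium should cleave the two aryl benzyl ethers and the primary benzyl ether, while the C5=C6 bond, a trisubstituted vinylogous carbonate, and the homobenzylic ester are expected to resist 1 atm of hydrogen at room temperature, so the three stereocentres are untouched.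

**Compound list**

1 | tert-butyl (R)-3-hydroxybutanoate | C[C@@H](O)CC(=O)OC(C)(C)C | starting material
2 | benzyl chloromethyl ether | ClCOCc1ccccc1 | starting material
3 | dilithium alkoxide enolate of 1 | C[C@@H]([O-])C=C([O-])OC(C)(C)C.[Li+].[Li+] | intermediate
4 | tert-butyl (2R,3R)-2-[(benzyloxy)methyl]-3-hydroxybutanoate | C[C@@H](O)[C@@H](COCc1ccccc1)C(=O)OC(C)(C)C | intermediate
5 | methyl propiolate | C#CC(=O)OC | starting material
6 | tert-butyl (2R,3R)-2-[(benzyloxy)methyl]-3-{[(E)-3-methoxy-3-oxoprop-1-en-1-yl]oxy}butanoate | COC(=O)/C=C/O[C@H](C)[C@@H](COCc1ccccc1)C(=O)OC(C)(C)C | intermediate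
7 | tert-butyl (2R,3R)-3-[1-(acetyloxy)-2-iodo-3-methoxy-3-oxopropoxy]-2-[(benzyloxy)methyl]butanoate (diastereomer mixture at the two new centres) | COC(=O)C(I)C(OC(C)=O)O[C@H](C)[C@@H](COCc1ccccc1)C(=O)OC(C)(C)C | intermediate
8 | tert-butyl (2R,3R)-2-[(benzyloxy)methyl]-3-{[(Z)-2-iodo-3-methoxy-3-oxoprop-1-en-1-yl]oxy}butanoate | COC(=O)/C(I)=C/O[C@H](C)[C@@H](COCc1ccccc1)C(=O)OC(C)(C)C | intermediate
9 | hydroxytyrosol, 4-(2-hydroxyethyl)benzene-1,2-diol | OCCc1ccc(O)c(O)c1 | starting material
10 | 2-[3,4-bis(benzyloxy)phenyl]ethanol | OCCc1ccc(OCc2ccccc2)c(OCc2ccccc2)c1 | intermediate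
11 | acryloyl chloride | C=CC(Cl)=O | starting material
12 | 2-[3,4-bis(benzyloxy)phenyl]ethyl acrylate | C=CC(=O)OCCc1ccc(OCc2ccccc2)c(OCc2ccccc2)c1 | intermediate
13 | 1-{2-[3,4-bis(benzyloxy)phenyl]ethyl} 5-methyl (2E,4E)-4-[({(2R,3R)-3-[(benzyloxy)methyl]-4-(tert-butoxy)-4-oxobutan-2-yl}oxy)methylidene]pent-2-enedioate | COC(=O)/C(=C/O[C@H](C)[C@@H](COCc1ccccc1)C(=O)OC(C)(C)C)/C=C/C(=O)OCCc1ccc(OCc2ccccc2)c(OCc2ccccc2)c1 | intermediate
14 | (2R,3R)-2-[(benzyloxy)methyl]-3-{[(1E,3E)-5-{2-[3,4-bis(benzyloxy)phenyl]ethoxy}-2-(methoxycarbonyl)-5-oxopenta-1,3-dien-1-yl]oxy}butanoic acid | COC(=O)/C(=C/O[C@H](C)[C@@H](COCc1ccccc1)C(O)=O)/C=C/C(=O)OCCc1ccc(OCc2ccccc2)c(OCc2ccccc2)c1 | intermediate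
15 | N-hydroxyphthalimide | ON1C(=O)c2ccccc2C1=O | starting material
16 | 1,3-dioxoisoindolin-2-yl (2R,3R)-2-[(benzyloxy)methyl]-3-{[(1E,3E)-5-{2-[3,4-bis(benzyloxy)phenyl]ethoxy}-2-(methoxycarbonyl)-5-oxopenta-1,3-dien-1-yl]oxy}butanoate | COC(=O)/C(=C/O[C@H](C)[C@@H](COCc1ccccc1)C(=O)ON1C(=O)c2ccccc2C1=O)/C=C/C(=O)OCCc1ccc(OCc2ccccc2)c(OCc2ccccc2)c1 | intermediate
17 | methyl (2R,3R,4S)-3-[(benzyloxy)methyl]-4-(2-{2-[3,4-bis(benzyloxy)phenyl]ethoxy}-2-oxoethyl)-2-methyl-3,4-dihydro-2H-pyran-5-carboxylate | COC(=O)C1=CO[C@H](C)[C@@H](COCc2ccccc2)[C@@H]1CC(=O)OCCc3ccc(OCc4ccccc4)c(OCc5ccccc5)c3 | intermediate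
18 | methyl (2R,3R,4S)-4-{2-[2-(3,4-dihydroxyphenyl)ethoxy]-2-oxoethyl}-3-(hydroxymethyl)-2-methyl-3,4-dihydro-2H-pyran-5-carboxylate | COC(=O)C1=CO[C@H](C)[C@@H](CO)[C@@H]1CC(=O)OCCc1ccc(O)c(O)c1 | target

**Step count and risks**

Total steps: 10. Longest linear sequence: 8 steps (steps 1, 2, 3, 6, 7, 8, 9, 10, from 1 to 18); steps 4 and 5 are the two-step side branch to 12.

Steps most likely to fail:

1. Step 9. Hydrogen transfer from the Hantzsch ester to the C3 radical may outpace ring closure, or closure at room temperature may show poor facial selectivity at C3 and C4. The fallback sets out from acid 14 and returns at 17. Acid 14 would be converted with N-hydroxypyridine-2-thione (ON1C=CC=CC1=S) and DIC (CH2Cl2, 0 °C, dark) into the thiohydroxamate (Barton) ester F1. On irradiation with a tungsten lamp in dilute CH2Cl2 at −20 °C, F1 should propagate a chain in which the C3 radical cyclises with no hydrogen donor present and the α-ester radical takes the pyridylthio group from a second molecule of F1, giving the 2-pyridyl sulfide F2. Reduction of the C–S bond with Bu3SnH and AIBN in toluene at 80 °C would then give 17.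

2. Step 3. The neighbouring tert-butyl ester carbonyl may capture the iodonium ion with loss of the tert-butyl group, or the secondary alkoxy group may be lost instead of acetate in the elimination. The fallback sets out from 6 and returns at 14. The tert-butyl ester would be cleaved first (CF3CO2H, CH2Cl2) to give the acid F3. Iodination of F3 with NIS and then Et3N should give the iodo acid F4, since a carboxyl group that captures the iodonium ion is expelled again on elimination just as acetate is. Heck coupling of F4, as its sodium salt under the palladium conditions of step 6, with acrylate 12 would give acid 14 directly; this order also keeps the acidolysis away from the arene-bearing intermediate.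

3. Step 6. Carbopalladation of the hindered alkenyl iodide may be slow, so that protodeiodination, oligomerisation of the acrylate or isomerisation of the enol ether geometry at 50 °C takes over. The fallback sets out from alcohol 10 and iodide 8 and returns at 13. Esterification of 10 with (E)-3-(tributylstannyl)acrylic acid (CCCC[Sn](CCCC)(CCCC)/C=C/C(O)=O; DIC, DMAP, CH2Cl2) would give the stannyl acrylate F5. Stille coupling of F5 with 8 (Pd2(dba)3, AsPh3, CuI, DMF, rt) should form the C4–C5 bond at room temperature with retention of both double-bond geometries.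

**Further compounds**

F1 | step 9 | 2-thioxopyridin-1(2H)-yl (2R,3R)-2-[(benzyloxy)methyl]-3-{[(1E,3E)-5-{2-[3,4-bis(benzyloxy)phenyl]ethoxy}-2-(methoxycarbonyl)-5-oxopenta-1,3-dien-1-yl]oxy}butanoate | COC(=O)/C(=C/O[C@H](C)[C@@H](COCc1ccccc1)C(=O)ON1C=CC=CC1=S)/C=C/C(=O)OCCc1ccc(OCc2ccccc2)c(OCc2ccccc2)c1
F2 | step 9 | methyl (2R,3R,4S)-3-[(benzyloxy)methyl]-4-[2-{2-[3,4-bis(benzyloxy)phenyl]ethoxy}-2-oxo-1-(pyridin-2-ylsulfanyl)ethyl]-2-methyl-3,4-dihydro-2H-pyran-5-carboxylate (both epimers at the sulfur-bearing carbon) | COC(=O)C1=CO[C@H](C)[C@@H](COCc2ccccc2)[C@@H]1C(Sc3ccccn3)C(=O)OCCc4ccc(OCc5ccccc5)c(OCc6ccccc6)c4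
F3 | step 3 | (2R,3R)-2-[(benzyloxy)methyl]-3-{[(E)-3-methoxy-3-oxoprop-1-en-1-yl]oxy}butanoic acid | COC(=O)/C=C/O[C@H](C)[C@@H](COCc1ccccc1)C(O)=O
F4 | step 3 | (2R,3R)-2-[(benzyloxy)methyl]-3-{[(Z)-2-iodo-3-methoxy-3-oxoprop-1-en-1-yl]oxy}butanoic acid | COC(=O)/C(I)=C/O[C@H](C)[C@@H](COCc1ccccc1)C(O)=O
F5 | step 6 | 2-[3,4-bis(benzyloxy)phenyl]ethyl (E)-3-(tributylstannyl)acrylate | CCCC[Sn](CCCC)(CCCC)/C=C/C(=O)OCCc1ccc(OCc2ccccc2)c(OCc2ccccc2)c1
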